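**Plan**

1. Locants used below: seven-membered ring C1(O-angeloyl)–C2=C3(CH3)–C4H2–C5(O-benzoyl)–C6H–C7(CH3); five-membered ring A is C7–C8–C9–C10(OH)(iPr)–C6; ring B is the carbocycle C1, C2, C3, C6, C7 that becomes the seven-membered ring. Enabling feature: C3 and C5 lie 1,3 to each other across C4H2, so the seven-membered ring is a masked cycloheptane-1,3-dione, that is, a cyclopentanone (C1, C2, C3, C6, C7) plus a ketene (C4–C5).
2. Cuts: both ester C–O bonds; C3–CH3 (coupling of a vinylogous triflate); C3–C4 and C5–C6 together (ketene [2+2] on a silyl enol ether, then retro-aldol opening of the old C3–C6 bond); C6–C10 (aldol condensation); C7–C8 (conjugate addition); C10–O (alkene hydration).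
3. Forward: ring B (bought cyclopentenone) → quaternary C7 → ring A closed to a cis-diquinane → C10 carbinol → ring B expanded by two carbons → C3 methyl, C1 and C5 oxygen → benzoate, angelate.
4. Stereochemistry: C7 from a chiral copper–carbene catalyst; C10 by oxygen delivery to the convex face of the cis-diquinane; C6 by equilibration to the trans-fused hydroazulenone; C1 by epoxidation anti to the angular methyl; C5 by hydroxyl-directed hydride delivery.

Key step: step 9

Remark: the absolute configuration is taken from the given SMILES; the ligand enantiomer in step 1 is the one that should give the (R)-ketone 4.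

**Step 1**
Reactants: 1 3-methylcyclopent-2-en-1-one; 2 5-bromo-2-methylpent-2-ene
Product: 4 (R)-3-methyl-3-(4-methylpent-3-en-1-yl)cyclopentan-1-one, via Grignard reagent 3 (not isolated)
Conditions: Mg, Et2O (2 to 3); Cu(OTf)2 (3 mol%), chiral C2-symmetric 4,5-diphenylimidazolinium chloride (carbene precursor, 4 mol%), 1, Et2O, −30 °C; aq. HCl
Reagents that add atoms: none
Why: copper-catalysed asymmetric conjugate addition of a Grignard reagent to a β-methyl cyclic enone, in which the chiral carbene–copper complex selects the enone face and so sets the quaternary centre C7.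

**Step 2**
Reactants: 4
Product: 5 3-(3-hydroxy-4-methylpentyl)-3-methylcyclopentan-1-ol (quaternary carbon as in 4, mixture at both carbinol carbons)
Conditions: BH3·SMe2, THF, 0 °C to rt; NaOH, H2O2, 0 °C
Reagents that add atoms: hydrogen peroxide, OO
Why: hydroboration–oxidation, in which borane reduces the ketone and adds anti-Markovnikov to the trisubstituted alkene so that oxygen ends on the secondary carbon C10; both new carbinol centres are removed in step 3.

**Step 3**
Reactants: 5
Product: 6 (S)-3-methyl-3-(4-methyl-3-oxopentyl)cyclopentan-1-one (same spatial arrangement as 4)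
Conditions: CrO3, H2SO4, acetone, 0 °C
Reagents that add atoms: none
Why: Jones oxidation of two unhindered secondary alcohols to the 1,6-diketone, with no other oxidisable group present.

**Step 4**
Reactants: 6
Product: 7 3a-methyl-6-(propan-2-yl)-3,3a,4,5-tetrahydropentalen-1(2H)-one (enone C3(=O)–C6=C10, C7 as in 4)
Conditions: KOH, MeOH, 65 °C
Reagents that add atoms: none
Why: intramolecular aldol condensation under thermodynamic control, in which only attack of C6 on the C10 ketone can dehydrate to a conjugated enone (the other aldols would need a bridgehead alkene and revert), closing ring A.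

**Step 5**
Reactants: 7
Product: 8 cis-fused 3a-methyl-6-(propan-2-yl)-3,3a,4,6a-tetrahydropentalen-1(2H)-one (alkene C9=C10, H6 cis to the angular methyl)
Conditions: KOtBu (3 equiv), tBuOH/THF, rt; inverse quench into AcOH/H2O, 0 °C
Reagents that add atoms: none
Why: deconjugation of an enone through its extended dienolate and kinetic α-protonation at C6, which can only give the cis-fused diquinane; recovered 7 is recycled.

**Step 6**
Reactants: 8
Product: 9 cis-fused 6-hydroxy-3a-methyl-6-(propan-2-yl)hexahydropentalen-1(2H)-one (6-OH cis to 3a-CH3 and 6a-H)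
Conditions: Co(acac)2 (20 mol%), PhSiH3, O2 (1 atm), iPrOH, rt
Reagents that add atoms: dioxygen, O=O
Why: Mukaiyama hydration, in which hydrogen-atom transfer to C9 gives the tertiary C10 radical and O2 should trap it on the convex face of the cis-diquinane, the face of H6 and the angular methyl, so the C10 hydroxyl ends cis to the methyl.

**Step 7**
Reactants: 9
Product: 11 cis-fused 3a-methyl-6-(propan-2-yl)-6-(trimethylsilyloxy)-4,5,6,6a-tetrahydropentalen-1(3aH)-one (enone C3(=O)–C2=C1), via bis-silyl enol ether 10 (not isolated)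
Conditions: LiN(iPr)2 (2.2 equiv), THF, −78 °C; Me3SiCl; then Pd(OAc)2 (1.0 equiv), MeCN, rt
Reagents that add atoms: chlorotrimethylsilane, C[Si](C)(C)Cl
Why: kinetic enolisation at the unhindered C2 (the C6 hydrogen is flanked by two fully substituted carbons) followed by Saegusa–Ito oxidation, with the tertiary alkoxide silylated in the same operation.

**Step 8**
Reactants: 11
Product: 12 1,6-bis(trimethylsilyloxy)-3a-methyl-6-(propan-2-yl)-3a,4,5,6-tetrahydropentalene (2-silyloxy diene C1=C2–C3(OSiMe3)=C6)
Conditions: Me3SiOTf, Et3N, CH2Cl2, 0 °C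
Reagents that add atoms: trimethylsilyl trifluoromethanesulfonate, C[Si](C)(C)OS(=O)(=O)C(F)(F)F
Why: soft enolisation of the enone at its only α′ position C6 gives the cross-conjugated silyl dienol ether regiospecifically, and because no free enolate is formed the β-silyloxy group at C10 is not eliminated.

**Step 9**
Reactants: 12
Product: 13 dichlorocyclobutanone adduct (C4Cl2 and C5=O span the old C3=C6 bond; cyclobutanone cis-fused to ring B, drawn on the face opposite the isopropyl group)
Conditions: Cl2CHCOCl (slow addition), Et3N, hexane, 25 °C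
Reagents that add atoms: dichloroacetyl chloride, O=C(Cl)C(Cl)Cl
Why: Dichloroketene, formed in the flask by dehydrochlorination, is attacked at its carbonyl carbon by C6, the nucleophilic terminus of the silyl enol ether, and the oxygen- and allyl-stabilised C3 centre collapses onto the CCl2 carbon in a concerted but highly asynchronous [π2s+π2a] addition, so C5–C6 and C3–C4 form in one operation. The closest known reaction type is the dichloroketene–trimethylsilyl enol ether cycloaddition used to expand cyclopentanone to cycloheptane-1,3-dione, together with the addition of ketenes to 2-silyloxy dienes at the silyloxy-bearing double bond. The ring closed is the cyclobutanone, by a formal [2+2] cycloaddition that is suprafacial on the alkene, so the four-membered ring is necessarily cis-fused to ring B. The new stereocentres C3 and C6 are set by approach of the ketene to the diene face opposite the isopropyl group, but both are erased in step 10, so face selectivity is not needed. What the step needs is site and regioselectivity: the silyloxy group makes C3=C6 the only electron-rich double bond (the C1=C2 vinyl group is unactivated and ketenes avoid [4+2] addition), and the enol ether polarity puts the carbonyl carbon on C6 and the CCl2 carbon on C3. The two chlorine atoms are activating helpers and are removed in step 10.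

**Step 10**
Reactants: 13
Product: 15 trans-fused 3-hydroxy-8a-methyl-3-(propan-2-yl)-1,2,3,3a-tetrahydroazulene-4,6(5H,8aH)-dione (3β-OH, 3aα-H, 8aβ-CH3; C1=C2, C3=O, C5=O; drawn as diketo tautomer), via chlorine-free siloxycyclobutanone 14 (not isolated)
Conditions: Zn dust, AcOH, Et2O, 0 °C to rt; then Bu4NF, AcOH, THF, 0 °C to rt
Reagents that add atoms: none
Why: reductive dechlorination followed by fluoride-triggered retro-aldol opening of the cyclobutanol (de Mayo-type two-carbon ring expansion), in which the C3–C6 bond breaks because C6 leaves as the enolate of the C5 ketone with loss of the strain of both small rings; dechlorination comes first so that the CCl2 carbon is not the better leaving carbanion, and C6, being α to the C5 ketone, should settle as the trans-fused epimer that keeps the C5 branch away from the isopropyl group.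

**Step 11**
Reactants: 15
Product: 16 3-hydroxy-8a-methyl-4-oxo-3-(propan-2-yl)-1,2,3,3a,4,8a-hexahydroazulen-6-yl trifluoromethanesulfonate (C1=C2–C3(OTf)=C4–C5=O)
Conditions: PhNTf2, Et3N, CH2Cl2, 0 °C to rt
Reagents that add atoms: N-phenylbis(trifluoromethanesulfonimide), O=S(=O)(N(c1ccccc1)S(=O)(=O)C(F)(F)F)C(F)(F)F
Why: O-sulfonylation of the β-diketone enolate at the less hindered oxygen on C3 (the C5 oxygen is shielded by C6 and its two fully substituted neighbours), giving the linearly conjugated vinylogous triflate; the tertiary alcohol is too hindered to react.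

**Step 12**
Reactants: 16
Product: 17 trans-fused 3-hydroxy-6,8a-dimethyl-3-(propan-2-yl)-2,3,3a,8a-tetrahydroazulen-4(1H)-one (dienone C5(=O)–C4=C3(CH3)–C2=C1)
Conditions: Me2Zn, Pd(PPh3)4 (5 mol%), THF, 0 °C to rt
Reagents that add atoms: dimethylzinc, C[Zn]C
Why: Negishi coupling of an electron-poor alkenyl triflate, which installs the C3 methyl under neutral conditions that spare the β-hydroxy ketone.

**Step 13**
Reactants: 17
Product: 18 7α,8α-epoxide of 17 (epoxide on C1–C2, anti to the angular methyl)
Conditions: mCPBA, NaHCO3, CH2Cl2, 0 °C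
Reagents that add atoms: 3-chloroperoxybenzoic acid, OOC(=O)c1cccc(Cl)c1
Why: Prilezhaev epoxidation of the more electron-rich γ,δ-alkene of the dienone, from the face opposite the axial methyl on the neighbouring C7, which sets C1.

**Step 14**
Reactants: 18
Product: 19 3β,8α-dihydroxy-6,8a-dimethyl-3-(propan-2-yl)-1,2,3,3a,8,8a-hexahydroazulen-4(5H)-one (C1-OH, C2=C3, C5=O)
Conditions: SmI2 (2.2 equiv), THF/MeOH, −78 °C
Reagents that add atoms: none
Why: SmI2 reductive opening of a γ,δ-epoxy enone, in which the samarium dienolate expels the C2–O bond and is protonated kinetically at C4, giving the C1 alcohol with retention and the C2=C3 alkene.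

**Step 15**
Reactants: 19
Product: 20 6,8a-dimethyl-3-(propan-2-yl)-1,2,3,3a,4,5,8,8a-octahydroazulene-3β,4α,8α-triol (3aα-H, 8aβ-CH3)
Conditions: Me4NBH(OAc)3, MeCN/AcOH, −20 °C
Reagents that add atoms: none
Why: Evans–Saksena reduction, in which the tertiary C10 hydroxyl binds boron and delivers hydride to the β face of the C5 ketone to give the anti-1,3-diol (C5-OH α); the acidic medium also removes the base-sensitive β,γ-enone before any acylation.

**Step 16**
Reactants: 20
Product: 21 3β,8α-dihydroxy-6,8a-dimethyl-3-(propan-2-yl)-1,2,3,3a,4,5,8,8a-octahydroazulen-4α-yl benzoate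
Conditions: BzCl (1.1 equiv), pyridine, CH2Cl2, −20 to 0 °C
Reagents that add atoms: benzoyl chloride, O=C(Cl)c1ccccc1
Why: site-selective acylation, in which the C5 hydroxyl (next to a methine) should react before the neopentylic allylic C1 hydroxyl, while the tertiary C10 hydroxyl is inert.

**Step 17**
Reactants: 21
Product: 22 target, 4α-benzoyloxy-3β-hydroxy-6,8a-dimethyl-3-(propan-2-yl)-1,2,3,3a,4,5,8,8a-octahydroazulen-8α-yl (Z)-2-methylbut-2-enoate
Conditions: angelic acid, 2,4,6-trichlorobenzoyl chloride, Et3N, toluene, rt; then 21, 60 °C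
Reagents that add atoms: angelic acid, C/C=C(/C)C(O)=O
Why: Yamaguchi-type mixed-anhydride esterification without a nucleophilic catalyst, the usual way to make angelates of hindered alcohols without Z-to-E isomerisation; the tertiary alcohol and the benzoate are untouched.

**Compound list**

1 | 3-methylcyclopent-2-en-1-one | CC1=CC(=O)CC1 | starting material
2 | 5-bromo-2-methylpent-2-ene | CC(C)=CCCBr | starting material
3 | (4-methylpent-3-en-1-yl)magnesium bromide | CC(C)=CCC[Mg]Br | intermediate
4 | (R)-3-methyl-3-(4-methylpent-3-en-1-yl)cyclopentan-1-one | CC(C)=CCC[C@]1(C)CCC(=O)C1 | intermediate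
5 | 3-(3-hydroxy-4-methylpentyl)-3-methylcyclopentan-1-ol (mixture at both carbinol carbons) | CC(C)C(O)CC[C@]1(C)CCC(O)C1 | intermediate
6 | (S)-3-methyl-3-(4-methyl-3-oxopentyl)cyclopentan-1-one | CC(C)C(=O)CC[C@]1(C)CCC(=O)C1 | intermediate
7 | 3a-methyl-6-(propan-2-yl)-3,3a,4,5-tetrahydropentalen-1(2H)-one | CC(C)C1=C2C(=O)CC[C@@]2(C)CC1 | intermediate
8 | cis-fused 3a-methyl-6-(propan-2-yl)-3,3a,4,6a-tetrahydropentalen-1(2H)-one | CC(C)C1=CC[C@]2(C)CCC(=O)[C@H]12 | intermediate
9 | cis-fused 6-hydroxy-3a-methyl-6-(propan-2-yl)hexahydropentalen-1(2H)-one (OH cis to 3a-CH3 and 6a-H) | C1CC(=O)[C@H]2[C@]1(C)CC[C@@]2(O)C(C)C | intermediate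
10 | trimethylsilyl enol ether (C2=C3) of 9 with the C10 oxygen also silylated | C1C=C(O[Si](C)(C)C)[C@H]2[C@]1(C)CC[C@@]2(O[Si](C)(C)C)C(C)C | intermediate
11 | cis-fused 3a-methyl-6-(propan-2-yl)-6-(trimethylsilyloxy)-4,5,6,6a-tetrahydropentalen-1(3aH)-one | C1=CC(=O)[C@H]2[C@]1(C)CC[C@@]2(O[Si](C)(C)C)C(C)C | intermediate
12 | 1,6-bis(trimethylsilyloxy)-3a-methyl-6-(propan-2-yl)-3a,4,5,6-tetrahydropentalene | C1=CC(O[Si](C)(C)C)=C2[C@]1(C)CC[C@@]2(O[Si](C)(C)C)C(C)C | intermediate
13 | dichlorocyclobutanone [2+2] adduct of 12 (CCl2 on C3, C=O on C6, cis-fused, anti to isopropyl) | C1=C[C@@]3(O[Si](C)(C)C)C(Cl)(Cl)C(=O)[C@@]32[C@]1(C)CC[C@@]2(O[Si](C)(C)C)C(C)C | intermediate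
14 | chlorine-free siloxycyclobutanone from 13 | C1=C[C@@]3(O[Si](C)(C)C)CC(=O)[C@@]32[C@]1(C)CC[C@@]2(O[Si](C)(C)C)C(C)C | intermediate
15 | trans-fused 3β-hydroxy-8aβ-methyl-3-(propan-2-yl)-1,2,3,3a-tetrahydroazulene-4,6(5H,8aH)-dione (3aα-H) | C1=CC(=O)CC(=O)[C@@H]2[C@]1(C)CC[C@@]2(O)C(C)C | intermediate
16 | 3-hydroxy-8a-methyl-4-oxo-3-(propan-2-yl)-1,2,3,3a,4,8a-hexahydroazulen-6-yl trifluoromethanesulfonate (stereocentres as in 15) | C1=CC(OS(=O)(=O)C(F)(F)F)=CC(=O)[C@@H]2[C@]1(C)CC[C@@]2(O)C(C)C | intermediate
17 | trans-fused 3β-hydroxy-6,8aβ-dimethyl-3-(propan-2-yl)-2,3,3a,8a-tetrahydroazulen-4(1H)-one | C1=CC(C)=CC(=O)[C@@H]2[C@]1(C)CC[C@@]2(O)C(C)C | intermediate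
18 | 7α,8α-epoxide of 17 | O1[C@@H]2[C@H]1C(C)=CC(=O)[C@@H]3[C@]2(C)CC[C@@]3(O)C(C)C | intermediate
19 | 3β,8α-dihydroxy-6,8aβ-dimethyl-3-(propan-2-yl)-1,2,3,3a,8,8a-hexahydroazulen-4(5H)-one | O[C@@H]1C=C(C)CC(=O)[C@@H]2[C@]1(C)CC[C@@]2(O)C(C)C | intermediate
20 | 6,8aβ-dimethyl-3-(propan-2-yl)-1,2,3,3a,4,5,8,8a-octahydroazulene-3β,4α,8α-triol | O[C@@H]1C=C(C)C[C@H](O)[C@@H]2[C@]1(C)CC[C@@]2(O)C(C)C | intermediate
21 | 4α-benzoate of triol 20 | O[C@@H]1C=C(C)C[C@H](OC(=O)c2ccccc2)[C@@H]2[C@]1(C)CC[C@@]2(O)C(C)C | intermediate
22 | 4α-benzoyloxy-3β-hydroxy-6,8aβ-dimethyl-3-(propan-2-yl)-1,2,3,3a,4,5,8,8a-octahydroazulen-8α-yl (Z)-2-methylbut-2-enoate | C/C=C(/C)C(=O)O[C@@H]1C=C(C)C[C@H](OC(=O)c2ccccc2)[C@@H]2[C@]1(C)CC[C@@]2(O)C(C)C | target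

**Count and risks**

Total step count: 17. Longest linear sequence: 17 steps (1 and 2 to 22).

Step 9 may fail through slow cycloaddition at the crowded C6 (flanked by two fully substituted carbons), so that ketene oligomerisation or addition at the C1=C2 vinyl group competes. The fallback sets out from 12: the more electrophilic N,N-dimethylketeniminium triflate (from N,N-dimethylacetamide, Tf2O and 2,4,6-collidine in CH2Cl2) should add to the silyl enol ether in a stepwise cationic [2+2] cycloaddition to give the cyclobutaniminium triflate F3. Hydrolysis with aqueous NaHCO3 gives the chlorine-free siloxycyclobutanone 14, where the route is rejoined at the fluoride stage of step 10.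

Step 6 may fail through poor facial selectivity in the trapping of the planar C10 radical, or through cobalt-hydride isomerisation of the β,γ-enone back to the conjugated enone. The fallback sets out from 8: mCPBA epoxidation, concerted and expected on the convex face, gives the epoxy ketone F1. LiBHEt3 in THF opens the epoxide at the secondary C9 and reduces the ketone to give the diol F2. Dess–Martin periodinane then oxidises only the secondary alcohol and returns to 9.

Step 16 may fail through loss of site selectivity between the two secondary alcohols, giving the wrong monoester or the diester. The fallback sets out from 19: Et3SiCl and imidazole in DMF protect the only secondary alcohol to give the C1 triethylsilyl ether F4. Me4NBH(OAc)3 reduces the C5 ketone under direction of the free C10 hydroxyl to give the alcohol F5. BzCl, pyridine and DMAP give the benzoate F6, and HF·pyridine in THF removes the silyl group and returns to 21.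

**Further compounds**

F1 | step 6 | convex-face C9–C10 epoxide of 8 (epoxy ketone) | CC(C)[C@]12O[C@H]1C[C@]3(C)CCC(=O)[C@H]23
F2 | step 6 | cis-fused 3a-methyl-6-(propan-2-yl)octahydropentalene-1,6-diol (6-OH cis to 3a-CH3, mixture at C1) | C1CC(O)[C@H]2[C@]1(C)CC[C@@]2(O)C(C)C
F3 | step 9 | cyclobutaniminium triflate from 12 and N,N-dimethylketeniminium | C1=C[C@@]3(O[Si](C)(C)C)CC(=[N+](C)C)[C@@]32[C@]1(C)CC[C@@]2(O[Si](C)(C)C)C(C)C.[O-]S(=O)(=O)C(F)(F)F
F4 | step 16 | 8α-triethylsilyl ether of 19 | CC[Si](CC)(CC)O[C@@H]1C=C(C)CC(=O)[C@@H]2[C@]1(C)CC[C@@]2(O)C(C)C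
F5 | step 16 | 8α-triethylsilyl ether of triol 20 | CC[Si](CC)(CC)O[C@@H]1C=C(C)C[C@H](O)[C@@H]2[C@]1(C)CC[C@@]2(O)C(C)C
F6 | step 16 | 8α-triethylsilyl ether of benzoate 21 | CC[Si](CC)(CC)O[C@@H]1C=C(C)C[C@H](OC(=O)c2ccccc2)[C@@H]2[C@]1(C)CC[C@@]2(O)C(C)C
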